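**Plan**

- Retrosynthesis: the O1–C8a aryl ether of ring C is cut first, giving a C8a bromide and a free C2 carbinol. Next the C4–C4a bond is cut (ring A aryl anion plus a β-silyloxy aldehyde carrying ring B and C2), then the C6–CH2 bond to the lavandulyl chain.
- Forward: the lavandulyl unit is made and coupled to 5-bromoresorcinol bis-MOM ether between the two oxygens. Ring A is then lithiated beside bromine and added to the ring B aldehyde. Ring C, the only ring formed, closes by palladium-catalysed O1–C8a etherification, after which C4 is oxidised and the MOM groups are removed.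
- Stereochemistry: the lavandulyl centre comes from an oxazolidinone-controlled deconjugative alkylation, and C2 from a Brown allylboration of the ring B aldehyde. No later step cleaves the C2–O bond.
- Enabling feature: O1–C8a is a simple aryl–oxygen bond of ring C, and C8a is meta to both ring A oxygens. A bromine taken from 5-bromoresorcinol therefore marks C8a and fixes the side chain at C6 rather than C8.

Key step: step 13

Remark: the carbon that becomes C4 is formed without control in step 11 and is carried as both epimers (left undefined in the SMILES of 23–25) until step 14 makes it a ketone. The lavandulyl centre keeps its geometry throughout, and its descriptor changes from S (alcohol 8) to R (aryl compounds) only through the priority rules.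

Abbreviations: lavandulyl = 5-methyl-2-(prop-1-en-2-yl)hex-4-en-1-yl; MOM = methoxymethyl; TES = triethylsilyl; TBS = tert-butyldimethylsilyl.

**Route**

Step 1
Reactants: 1 (S)-4-benzyl-1,3-oxazolidin-2-one; 2 3-methylbut-2-enoyl chloride
Product: 4 (S)-4-benzyl-3-(3-methylbut-2-enoyl)-1,3-oxazolidin-2-one, via N-lithio oxazolidinone 3 (not isolated)
Conditions: n-BuLi, THF, −78 °C; then 2, −78 → 0 °C
Reagents that add atoms: none
Why: N-acylation of the lithium oxazolidinide by the acid chloride is the standard imide formation, and the absence of an amine base avoids vinylketene formation and deconjugation of the senecioyl group.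

Step 2
Reactants: 4; 5 1-bromo-3-methylbut-2-ene (prenyl bromide)
Product: 7 (S)-4-benzyl-3-[(2S)-5-methyl-2-(prop-1-en-2-yl)hex-4-enoyl]-1,3-oxazolidin-2-one, via sodium dienolate 6 (not isolated)
Conditions: NaN(SiMe3)2, THF, −78 °C; then 5, −78 → −40 °C
Reagents that add atoms: none
Why: Evans-type deconjugative α-alkylation, in which γ-deprotonation gives the chelated sodium Z-dienolate and prenyl bromide should attack its α-carbon on the face opposite the benzyl group, setting the (2S) centre that becomes the lavandulyl stereocentre.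

Step 3
Reactants: 7
Product: 8 (S)-lavandulol, (2S)-5-methyl-2-(prop-1-en-2-yl)hex-4-en-1-ol
Conditions: LiBH4, MeOH (1 equiv), Et2O, 0 °C; aq. NaOH
Reagents that add atoms: none
Why: Reductive cleavage of the N-acyl oxazolidinone with LiBH4 gives the primary alcohol and returns the auxiliary without touching the α-stereocentre or the two alkenes.

Step 4
Reactants: 8
Product: 9 (S)-lavandulyl trifluoromethanesulfonate
Conditions: Tf2O, pyridine, CH2Cl2, −78 → −30 °C; cold pentane filtration, used at once
Reagents that add atoms: trifluoromethanesulfonic anhydride, O=S(=O)(OS(=O)(=O)C(F)(F)F)C(F)(F)F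
Why: O-triflation of a primary alcohol at low temperature involves only the O–H bond, so the adjacent stereocentre is untouched and the CH2 carbon becomes electrophilic enough for the coupling in step 6.

Step 5
Reactants: 10 5-bromoresorcinol
Product: 11 1-bromo-3,5-bis(methoxymethoxy)benzene
Conditions: MOMCl, iPr2NEt, CH2Cl2, 0 °C → rt
Reagents that add atoms: chloromethyl methyl ether, COCCl
Why: Williamson-type O-alkylation of both phenols gives the bis-acetal whose oxygens direct the two later ring metalations.

Step 6
Reactants: 11; 9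
Product: 14 5-bromo-1,3-bis(methoxymethoxy)-2-[(2R)-5-methyl-2-(prop-1-en-2-yl)hex-4-en-1-yl]benzene, via aryllithium 12 (not isolated), via arylmagnesium bromide 13 (not isolated)
Conditions: LiN(iPr)2 (11 in slight excess), THF, −78 °C; MgBr2·OEt2, −78 → −30 °C; CuBr·SMe2 (10 mol %), 9, −30 → 0 °C
Reagents that add atoms: none
Why: Directed ortho-metalation with the amide base removes the proton flanked by both OMOM groups without bromine–lithium exchange, and the derived aryl Grignard reagent couples with the primary triflate under copper catalysis (copper-catalysed Grignard–alkyl triflate cross-coupling), a substitution at CH2 that leaves the neighbouring stereocentre unchanged.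

Step 7
Reactants: 15 2,4,6-trihydroxybenzaldehyde
Product: 16 2,4,6-tris(methoxymethoxy)benzaldehyde
Conditions: NaH, MOMCl, DMF, 0 °C → rt
Reagents that add atoms: chloromethyl methyl ether, COCCl
Why: Exhaustive Williamson O-alkylation of the sodium phenoxides protects all three hydroxyls, NaH being needed for the two hydrogen-bonded ortho hydroxyls.

Step 8
Reactants: 16
Product: 18 (1S)-1-[2,4,6-tris(methoxymethoxy)phenyl]but-3-en-1-ol, via borinate ester 17 (not isolated)
Conditions: (−)-Ipc2B(allyl), Et2O, −78 °C; then NaOH, H2O2, 0 °C → rt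
Reagents that add atoms: (−)-B-allyldiisopinocampheylborane (from (+)-α-pinene), C=CCB([C@@H]1C[C@@H]2C[C@H]([C@H]1C)C2(C)C)[C@@H]1C[C@@H]2C[C@H]([C@H]1C)C2(C)C
Why: Brown asymmetric allylboration, whose chair-like six-membered transition state should deliver the allyl group to the Si face of the aldehyde and so set the (S) carbinol that becomes C2, while the basic oxidative work-up spares the acid-labile benzylic alcohol.

Step 9
Reactants: 18
Product: 19 (1S)-1-(triethylsilyloxy)-1-[2,4,6-tris(methoxymethoxy)phenyl]but-3-ene
Conditions: TESCl, imidazole, DMF, 0 °C → rt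
Reagents that add atoms: chlorotriethylsilane, CC[Si](Cl)(CC)CC
Why: Silylation of the secondary alcohol masks the C2 oxygen for the aldehyde and organolithium steps and is removable later with fluoride under non-acidic conditions.

Step 10
Reactants: 19
Product: 21 (3S)-3-(triethylsilyloxy)-3-[2,4,6-tris(methoxymethoxy)phenyl]propanal, via vicinal diol 20 (not isolated)
Conditions: OsO4 (2 mol %), NaIO4, 2,6-lutidine, dioxane/H2O, rt
Reagents that add atoms: OsO4, O=[Os](=O)(=O)=O; NaIO4, [Na+].[O-]I(=O)(=O)=O
Why: Johnson–Lemieux oxidative cleavage (catalytic dihydroxylation, then glycol cleavage by periodate, buffered by 2,6-lutidine) converts the only alkene present into the aldehyde and is placed before the lavandulyl alkenes enter the molecule.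

Step 11
Reactants: 14; 21
Product: 23 (3S)-1-{2-bromo-4,6-bis(methoxymethoxy)-5-[(2R)-lavandulyl]phenyl}-3-(triethylsilyloxy)-3-[2,4,6-tris(methoxymethoxy)phenyl]propan-1-ol (both C1 epimers), via bromoaryllithium 22 (not isolated)
Conditions: lithium 2,2,6,6-tetramethylpiperidide (14 in slight excess), THF, −78 °C; then 21, −78 °C; H2O
Reagents that add atoms: none
Why: Directed ortho-lithiation by the hindered amide removes the ring proton flanked by bromine and OMOM (both such positions are equivalent), and at −78 °C the ortho-bromoaryllithium should add to the aldehyde (1,2-addition) faster than it loses LiBr, forming the C4–C4a bond with a carbinol centre that need not be controlled.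

Step 12
Reactants: 23
Product: 24 (3S)-1-{2-bromo-4,6-bis(methoxymethoxy)-5-[(2R)-lavandulyl]phenyl}-3-[2,4,6-tris(methoxymethoxy)phenyl]propane-1,3-diol (both C1 epimers)
Conditions: Bu4NF, THF, 0 °C
Reagents that add atoms: none
Why: Fluoride-mediated desilylation cleaves only the Si–O bond, so the C2 carbinol is released with its configuration intact and without the acid that would ionise this electron-rich benzylic alcohol.

Step 13
Reactants: 24
Product: 25 (2S)-5,7-bis(methoxymethoxy)-6-[(2R)-lavandulyl]-2-[2,4,6-tris(methoxymethoxy)phenyl]chroman-4-ol (both C4 epimers)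
Conditions: Pd(OAc)2 (5 mol %), 2-(di-tert-butylphosphino)-1,1'-binaphthyl (6 mol %), Cs2CO3, toluene, 65 °C, dilute
Reagents that add atoms: none
Why: Pd(OAc)2 (divalent palladium) is reduced in the flask to zerovalent palladium, which inserts into the C8a–Br bond; Cs2CO3 then converts the C2 hydroxyl into a palladium-bound alkoxide and C–O reductive elimination forms O1–C8a. The closest known reaction type is the intramolecular Buchwald–Hartwig etherification of aryl bromides by secondary alcohols, which gives chromans without loss of configuration at the carbinol carbon. Ring C closes by reductive elimination from a seven-membered aryl(alkoxo)palladium chelate, a 6-exo-type closure of the C2 oxygen onto C8a. No stereocentre is created: C2 stays S because only its O–H bond is involved, and the two C4 epimers simply give cis and trans flavan-4-ols that merge in step 14. The step needs the C2 hydroxyl, not the C4 hydroxyl, to react, and C–O reductive elimination has to be faster than β-hydride loss from the alkoxide; C4–O closure would give a four-membered benzoxete, the five-membered chelate of a C4 alkoxide holds its C4–H bond away from palladium, and the bulky di-tert-butyl biaryl phosphine accelerates reductive elimination. Leaving C4 at the alcohol level means the base meets no β-hydroxy ketone, so neither retro-aldol cleavage nor elimination to a chalcone can occur.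

Step 14
Reactants: 25
Product: 26 (2S)-5,7-bis(methoxymethoxy)-6-[(2R)-lavandulyl]-2-[2,4,6-tris(methoxymethoxy)phenyl]chroman-4-one
Conditions: Dess–Martin periodinane, NaHCO3, CH2Cl2, 0 °C → rt
Reagents that add atoms: none
Why: Dess–Martin oxidation of the benzylic secondary alcohol is essentially neutral when buffered, merges both C4 epimers into one ketone and leaves the alkenes, the MOM acetals and the C2 ether untouched.

Step 15
Reactants: 26
Product: 27 (2S)-5,7-dihydroxy-6-[(2R)-lavandulyl]-2-(2,4,6-trihydroxyphenyl)chroman-4-one (CNP0107340.3)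
Conditions: HCl (3 M aq.), MeOH, 25 → 40 °C, stopped as soon as conversion is complete
Reagents that add atoms: none
Why: Acid-catalysed acetal cleavage (transacetalisation to methanol) removes all five MOM groups, the temperature being kept low so that neither the isopropenyl group cyclises onto a neighbouring phenol nor the C2–O1 bond ionises.

**Compound list**

1 | (S)-4-benzyl-1,3-oxazolidin-2-one | O=C1N[C@@H](Cc2ccccc2)CO1 | starting material
2 | 3-methylbut-2-enoyl chloride | CC(C)=CC(=O)Cl | starting material
3 | N-lithio (S)-4-benzyl-1,3-oxazolidin-2-one | [Li]N1[C@@H](Cc2ccccc2)COC1=O | intermediate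
4 | (S)-4-benzyl-3-(3-methylbut-2-enoyl)-1,3-oxazolidin-2-one | CC(C)=CC(=O)N1[C@@H](Cc2ccccc2)COC1=O | intermediate
5 | 1-bromo-3-methylbut-2-ene | CC(C)=CCBr | starting material
6 | sodium Z-dienolate of 4 | C=C(C)/C=C(\O[Na])N1[C@@H](Cc2ccccc2)COC1=O | intermediate
7 | (S)-4-benzyl-3-[(2S)-5-methyl-2-(prop-1-en-2-yl)hex-4-enoyl]-1,3-oxazolidin-2-one | C=C(C)[C@H](CC=C(C)C)C(=O)N1[C@@H](Cc2ccccc2)COC1=O | intermediate
8 | (S)-lavandulol | C=C(C)[C@H](CC=C(C)C)CO | intermediate
9 | (S)-lavandulyl trifluoromethanesulfonate | C=C(C)[C@H](CC=C(C)C)COS(=O)(=O)C(F)(F)F | intermediate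
10 | 5-bromoresorcinol | Oc1cc(O)cc(Br)c1 | starting material
11 | 1-bromo-3,5-bis(methoxymethoxy)benzene | COCOc1cc(Br)cc(OCOC)c1 | intermediate
12 | 4-bromo-2,6-bis(methoxymethoxy)phenyllithium | [Li]c1c(OCOC)cc(Br)cc1OCOC | intermediate
13 | 4-bromo-2,6-bis(methoxymethoxy)phenylmagnesium bromide | Br[Mg]c1c(OCOC)cc(Br)cc1OCOC | intermediate
14 | 5-bromo-1,3-bis(methoxymethoxy)-2-[(2R)-lavandulyl]benzene | C=C(C)[C@H](CC=C(C)C)Cc1c(OCOC)cc(Br)cc1OCOC | intermediate
15 | 2,4,6-trihydroxybenzaldehyde | O=Cc1c(O)cc(O)cc1O | starting material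
16 | 2,4,6-tris(methoxymethoxy)benzaldehyde | COCOc1cc(OCOC)c(C=O)c(OCOC)c1 | intermediate
17 | diisopinocampheylborinate of 18 | C=CC[C@H](OB([C@@H]1C[C@@H]2C[C@H]([C@H]1C)C2(C)C)[C@@H]1C[C@@H]2C[C@H]([C@H]1C)C2(C)C)c1c(OCOC)cc(OCOC)cc1OCOC | intermediate
18 | (1S)-1-[2,4,6-tris(methoxymethoxy)phenyl]but-3-en-1-ol | C=CC[C@H](O)c1c(OCOC)cc(OCOC)cc1OCOC | intermediate
19 | (1S)-1-(triethylsilyloxy)-1-[2,4,6-tris(methoxymethoxy)phenyl]but-3-ene | C=CC[C@H](O[Si](CC)(CC)CC)c1c(OCOC)cc(OCOC)cc1OCOC | intermediate
20 | (4S)-4-(triethylsilyloxy)-4-[2,4,6-tris(methoxymethoxy)phenyl]butane-1,2-diol (both C2 epimers) | OCC(O)C[C@H](O[Si](CC)(CC)CC)c1c(OCOC)cc(OCOC)cc1OCOC | intermediate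
21 | (3S)-3-(triethylsilyloxy)-3-[2,4,6-tris(methoxymethoxy)phenyl]propanal | O=CC[C@H](O[Si](CC)(CC)CC)c1c(OCOC)cc(OCOC)cc1OCOC | intermediate
22 | 2-bromo-4,6-bis(methoxymethoxy)-5-[(2R)-lavandulyl]phenyllithium | C=C(C)[C@H](CC=C(C)C)Cc1c(OCOC)cc(Br)c([Li])c1OCOC | intermediate
23 | (3S)-1-{2-bromo-4,6-bis(methoxymethoxy)-5-[(2R)-lavandulyl]phenyl}-3-(triethylsilyloxy)-3-[2,4,6-tris(methoxymethoxy)phenyl]propan-1-ol (both C1 epimers) | C=C(C)[C@H](CC=C(C)C)Cc1c(OCOC)cc(Br)c(c1OCOC)C(O)C[C@H](O[Si](CC)(CC)CC)c1c(OCOC)cc(OCOC)cc1OCOC | intermediate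
24 | (3S)-1-{2-bromo-4,6-bis(methoxymethoxy)-5-[(2R)-lavandulyl]phenyl}-3-[2,4,6-tris(methoxymethoxy)phenyl]propane-1,3-diol (both C1 epimers) | C=C(C)[C@H](CC=C(C)C)Cc1c(OCOC)cc(Br)c(c1OCOC)C(O)C[C@H](O)c1c(OCOC)cc(OCOC)cc1OCOC | intermediate
25 | (2S)-5,7-bis(methoxymethoxy)-6-[(2R)-lavandulyl]-2-[2,4,6-tris(methoxymethoxy)phenyl]chroman-4-ol (both C4 epimers) | C=C(C)[C@H](CC=C(C)C)Cc1c(OCOC)cc2c(c1OCOC)C(O)C[C@@H](c1c(OCOC)cc(OCOC)cc1OCOC)O2 | intermediate
26 | (2S)-5,7-bis(methoxymethoxy)-6-[(2R)-lavandulyl]-2-[2,4,6-tris(methoxymethoxy)phenyl]chroman-4-one | C=C(C)[C@H](CC=C(C)C)Cc1c(OCOC)cc2c(c1OCOC)C(=O)C[C@@H](c1c(OCOC)cc(OCOC)cc1OCOC)O2 | intermediate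
27 | (2S)-5,7-dihydroxy-6-[(2R)-lavandulyl]-2-(2,4,6-trihydroxyphenyl)chroman-4-one | C=C(C)[C@H](CC=C(C)C)Cc1c(O)cc2c(c1O)C(=O)C[C@@H](c1c(O)cc(O)cc1O)O2 | target

**Step count**

Total: 15 steps. Longest linear sequence: 10 steps (steps 1–4, 6, 11–15, counted from oxazolidinone 1).

**Steps most likely to fail**

Step 13. The palladium alkoxide may undergo β-hydride elimination instead of C–O reductive elimination, so that a carbinol is oxidised and bromine is replaced by hydrogen. The free C4 hydroxyl, next to the palladium-bearing carbon, is the likeliest entry to this path. The fallback masks that hydroxyl during ring closure. Setting out from 23, TBSOTf and 2,6-lutidine (CH2Cl2, −78 °C) silylate the free hydroxyl to give the mixed bis-silyl ether F1. HF·pyridine buffered with pyridine (THF, 0 °C) then removes only the triethylsilyl group to give the TBS-protected bromo carbinol F2. The same Pd(OAc)2, phosphine and Cs2CO3 conditions close ring C to the 4-O-TBS flavan F3, and Bu4NF (THF) releases flavan-4-ol 25, where the route is rejoined.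

Step 6. Deprotonation may occur beside bromine instead of between the oxygens, or E2 elimination and ionisation of the β-branched homoallylic triflate may outpace substitution by the hindered aryl metal. The fallback replaces the anion alkylation by a Negishi cross-coupling. Setting out from 10, I2 and NaHCO3 in water iodinate between the hydroxyls to give 5-bromo-2-iodoresorcinol F4, and MOMCl with iPr2NEt gives 5-bromo-2-iodo-1,3-bis(methoxymethoxy)benzene F5. Setting out from 8, I2, PPh3 and imidazole give (S)-lavandulyl iodide F6, which Zn dust (THF, 40 °C) converts in the flask into (S)-lavandulylzinc iodide F7. Coupling of the two at the C–I bond with Pd(OAc)2 and SPhos (THF, rt), where the C–Br bond should react more slowly, comes back to the route at 14.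

Step 11. Ring deprotonation may be incomplete, the ortho-bromoaryllithium may lose LiBr to an aryne, or residual amide base may enolise aldehyde 21 and eliminate its silyloxy group. The fallback separates metalation from addition. Setting out from 14, lithiation with excess lithium 2,2,6,6-tetramethylpiperidide (THF, −78 °C) followed by I2, a quench that tolerates excess base, gives 1-bromo-2-iodo-3,5-bis(methoxymethoxy)-4-[(2R)-lavandulyl]benzene F8. iPrMgCl·LiCl (THF, −40 °C) exchanges only the iodine to give the amine-free 2-bromo-4,6-bis(methoxymethoxy)-5-[(2R)-lavandulyl]phenylmagnesium chloride F9, which is stable at that temperature and adds to 21 to come back to the route at 23.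

**Further compounds**

F1 | step 13 | (3S)-1-{2-bromo-4,6-bis(methoxymethoxy)-5-[(2R)-lavandulyl]phenyl}-1-(tert-butyldimethylsilyloxy)-3-(triethylsilyloxy)-3-[2,4,6-tris(methoxymethoxy)phenyl]propane (both C1 epimers) | C=C(C)[C@H](CC=C(C)C)Cc1c(OCOC)cc(Br)c(c1OCOC)C(O[Si](C)(C)C(C)(C)C)C[C@H](O[Si](CC)(CC)CC)c1c(OCOC)cc(OCOC)cc1OCOC
F2 | step 13 | (1S)-3-{2-bromo-4,6-bis(methoxymethoxy)-5-[(2R)-lavandulyl]phenyl}-3-(tert-butyldimethylsilyloxy)-1-[2,4,6-tris(methoxymethoxy)phenyl]propan-1-ol (both C3 epimers) | C=C(C)[C@H](CC=C(C)C)Cc1c(OCOC)cc(Br)c(c1OCOC)C(O[Si](C)(C)C(C)(C)C)C[C@H](O)c1c(OCOC)cc(OCOC)cc1OCOC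
F3 | step 13 | (2S)-4-(tert-butyldimethylsilyloxy)-5,7-bis(methoxymethoxy)-6-[(2R)-lavandulyl]-2-[2,4,6-tris(methoxymethoxy)phenyl]chroman (both C4 epimers) | C=C(C)[C@H](CC=C(C)C)Cc1c(OCOC)cc2c(c1OCOC)C(O[Si](C)(C)C(C)(C)C)C[C@@H](c1c(OCOC)cc(OCOC)cc1OCOC)O2
F4 | step 6 | 5-bromo-2-iodobenzene-1,3-diol | Oc1cc(Br)cc(O)c1I
F5 | step 6 | 5-bromo-2-iodo-1,3-bis(methoxymethoxy)benzene | COCOc1cc(Br)cc(OCOC)c1I
F6 | step 6 | (S)-lavandulyl iodide | C=C(C)[C@H](CC=C(C)C)CI
F7 | step 6 | (S)-lavandulylzinc iodide | C=C(C)[C@H](CC=C(C)C)C[Zn]I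
F8 | step 11 | 1-bromo-2-iodo-3,5-bis(methoxymethoxy)-4-[(2R)-lavandulyl]benzene | C=C(C)[C@H](CC=C(C)C)Cc1c(OCOC)cc(Br)c(I)c1OCOC
F9 | step 11 | 2-bromo-4,6-bis(methoxymethoxy)-5-[(2R)-lavandulyl]phenylmagnesium chloride | C=C(C)[C@H](CC=C(C)C)Cc1c(OCOC)cc(Br)c([Mg]Cl)c1OCOC
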